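A direct plan would take apigenin A1, oxidise C6 with PhI(OAc)2 to the aryliodonium phenolate A2, exchange the iodonium group for methoxy to reach hispidulin A3, and sulfate the 7- and 4'-hydroxyls. Its weakest steps would be:
- the hypervalent-iodine attack on an unprotected triphenol, where the C6/C8 choice would rest only on the 5-OH chelate and the ring B phenol could be oxidised;
- the replacement of the iodonium group by OMe through a metal carbene in methanol, an aryl C–O bond formation that would have to outrun phenyl migration to a 2-iodophenyl ether and insertion into the substrate's own phenols;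
- the late bis-sulfation of a free triphenol, where the 5-OH would be spared only by its hydrogen bond.

The route would rest on cutting ring C at three bonds, O1–C8a, C4–C4a and O1–C2: ring A would enter as a 3-benzyloxy-4-methoxy-5-(4-methoxybenzyloxy)benzyne, and C2–C4 with ring B as an arylpropiolic acid. The feature exploited is that C5 bears oxygen and C8 hydrogen: the C5 ether flanks aryne carbon C4a and so sends the carboxylate oxygen to C8a and the acyl carbon to C4a, after which the phenoxide closes the pyranone, all in one operation. The 6-methoxy group is bought in 2-methoxyresorcinol, so no flavone is oxidised and no C6/C8 choice arises; O5 stays benzylated through sulfation, so sulfate can enter only at O7 and O4'.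

Key step: step 9

Remark: the target is achiral, so no stereocentre has to be set; the free acid is taken to be isolated cold by cation exchange and freeze-drying, because aryl hydrogen sulfates hydrolyse in their own acid.

Step 1
Reactants: 1 2-methoxyresorcinol (2-methoxybenzene-1,3-diol)
Product: 3 2,4-dihydroxy-3-methoxybenzaldehyde, via aryl iminium chloride 2 (not isolated)
Conditions: POCl3 (1.2 equiv), DMF (1.5 equiv), MeCN, 0 °C to rt; then H2O, 50 °C
Reagents that add atoms: N,N-dimethylformamide, CN(C)C=O; water, O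
Why: Vilsmeier–Haack formylation of a resorcinol, in which the only activated positions (C4 and C6) are equivalent by symmetry, so one aldehyde should form, and its carbonyl group then tells the two hydroxyls apart.

Step 2
Reactants: 3 2,4-dihydroxy-3-methoxybenzaldehyde
Product: 4 2-hydroxy-3-methoxy-4-[(4-methoxybenzyl)oxy]benzaldehyde
Conditions: 4-methoxybenzyl chloride (1.05 equiv), KHCO3 (1.5 equiv), KI (10 mol %), MeCN, 70 °C
Reagents that add atoms: 4-methoxybenzyl chloride, COc1ccc(CCl)cc1
Why: Williamson etherification with a weak base, which should alkylate only the more acidic 4-OH (para to the formyl group) because the 2-OH is held in a hydrogen bond to the carbonyl oxygen.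

Step 3
Reactants: 4 2-hydroxy-3-methoxy-4-[(4-methoxybenzyl)oxy]benzaldehyde
Product: 5 2-(benzyloxy)-3-methoxy-4-[(4-methoxybenzyl)oxy]benzaldehyde
Conditions: BnBr (1.3 equiv), K2CO3 (2 equiv), DMF, 60 °C
Reagents that add atoms: benzyl bromide, BrCc1ccccc1
Why: Williamson etherification under more forcing conditions, which breaks the chelate and benzylates the remaining phenol, the oxygen that will become O5 of the flavone.

Step 4
Reactants: 5 2-(benzyloxy)-3-methoxy-4-[(4-methoxybenzyl)oxy]benzaldehyde
Product: 7 2-(benzyloxy)-3-methoxy-4-[(4-methoxybenzyl)oxy]phenol, via aryl formate 6 (not isolated)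
Conditions: mCPBA (1.2 equiv), CH2Cl2, 0 °C to rt; then K2CO3 (0.2 equiv), MeOH, rt
Reagents that add atoms: 3-chloroperoxybenzoic acid (mCPBA), O=C(OO)c1cccc(Cl)c1
Why: Baeyer–Villiger (Dakin-type) oxidation of an electron-rich benzaldehyde, in which the aryl group with ortho and para alkoxy groups migrates in preference to hydride, and methanolysis of the formate frees the phenol whose oxygen will serve as the triflate leaving group on C4a.

Step 5
Reactants: 7 2-(benzyloxy)-3-methoxy-4-[(4-methoxybenzyl)oxy]phenol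
Product: 8 2-(benzyloxy)-6-bromo-3-methoxy-4-[(4-methoxybenzyl)oxy]phenol
Conditions: NBS (1.0 equiv), iPr2NH (10 mol %), CH2Cl2, −20 °C, dark
Reagents that add atoms: N-bromosuccinimide, O=C1CCC(=O)N1Br
Why: amine-mediated electrophilic ortho-bromination of a phenol, for which C6 is the only free position ortho to the hydroxyl (C2 and the para position C4 are blocked) and the hydroxyl should outweigh the ethers that activate C5.

Step 6
Reactants: 8 2-(benzyloxy)-6-bromo-3-methoxy-4-[(4-methoxybenzyl)oxy]phenol
Product: 11 2-(benzyloxy)-3-methoxy-4-[(4-methoxybenzyl)oxy]-6-(trimethylsilyl)phenyl trifluoromethanesulfonate, via aryl trimethylsilyl ether 9 (not isolated), via lithium silylphenoxide 10 (not isolated)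
Conditions: HMDS (1.0 equiv), THF, 65 °C, then evaporate; n-BuLi (1.1 equiv), THF, −78 °C; Tf2O (1.2 equiv), −78 to 0 °C
Reagents that add atoms: hexamethyldisilazane, C[Si](C)(C)N[Si](C)(C)C; trifluoromethanesulfonic anhydride, O=S(=O)(OS(=O)(=O)C(F)(F)F)C(F)(F)F; n-butyllithium, [Li]CCCC (lithium of 10 only)
Why: O-silylation, bromine–lithium exchange with retro-Brook 1,3 shift of silicon from oxygen to carbon, and O-triflation, the standard entry to 2-(trimethylsilyl)aryl triflates and here the direct analogue of the usual 3-methoxybenzyne precursor.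

Step 7
Reactants: 12 4-iodophenol
Product: 13 1-iodo-4-[(4-methoxybenzyl)oxy]benzene
Conditions: 4-methoxybenzyl chloride (1.1 equiv), K2CO3 (1.5 equiv), DMF, 60 °C
Reagents that add atoms: 4-methoxybenzyl chloride, COc1ccc(CCl)cc1
Why: Williamson etherification of a simple phenol, giving the future O4' the same acid-labile group as O7.

Step 8
Reactants: 13 1-iodo-4-[(4-methoxybenzyl)oxy]benzene; 14 propiolic acid
Product: 15 3-{4-[(4-methoxybenzyl)oxy]phenyl}prop-2-ynoic acid
Conditions: Pd(PPh3)2Cl2 (2.5 mol %), 1,4-bis(diphenylphosphino)butane (5 mol %), DBU (2.2 equiv), DMSO, rt; then cold 1 M HCl to pH 3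
Reagents that add atoms: none
Why: copper-free Sonogashira coupling of an aryl iodide with propiolic acid as its amidinium salt, which at room temperature should stop at the arylpropiolic acid because the decarboxylative second coupling needs heat.

Step 9
Reactants: 11 2-(benzyloxy)-3-methoxy-4-[(4-methoxybenzyl)oxy]-6-(trimethylsilyl)phenyl trifluoromethanesulfonate; 15 3-{4-[(4-methoxybenzyl)oxy]phenyl}prop-2-ynoic acid
Product: 18 5-(benzyloxy)-6-methoxy-7-[(4-methoxybenzyl)oxy]-2-{4-[(4-methoxybenzyl)oxy]phenyl}-4H-chromen-4-one, via aryne 16 (not isolated), via hydroxyaryl ynone 17 (not isolated)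
Conditions: 11 (1.0 equiv), 15 (1.2 equiv), CsF (4 equiv), THF, sealed tube, 100 °C, 24 h; then Et2NH (2 equiv), EtOH, 60 °C
Reagents that add atoms: none
Why: Fluoride removes the silyl group of 11 and triflate leaves to give aryne 16 (C4a≡C8a in flavone numbering); the caesium carboxylate of 15 adds through oxygen, the aryl anion so formed attacks the ester carbonyl (4-exo-trig, a benzoxetene alkoxide) and ring opening delivers the 2-acylphenoxide of ynone 17, a net insertion of the aryne into the C–O bond of the acid. The closest known reaction type is this same aryne–carboxylic acid C–O insertion, which with arylpropiolic acids is known to run on to flavones. Ring C then closes by 6-endo-dig conjugate addition of the phenoxide O1 to C2 of the ynone, so that O1–C8a, C4–C4a and O1–C2 are made in one flask, and no stereocentre is formed. The first selectivity needed is the sense of addition to the unsymmetrical aryne: the benzyloxy group on C5 flanks C4a, stabilises negative charge there by induction and distorts the triple bond so that the nucleophile attacks the distal, unhindered carbon C8a, as with 3-methoxybenzyne, while the ethers on C6 and C7 are remote and largely cancel. The second selectivity, 6-endo against 5-exo closure (flavone against aurone), should be favoured in the aprotic medium, where the exo adduct can revert, and the diethylamine treatment converts any ynone left over into the flavone through its enaminone.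

Step 10
Reactants: 18 5-(benzyloxy)-6-methoxy-7-[(4-methoxybenzyl)oxy]-2-{4-[(4-methoxybenzyl)oxy]phenyl}-4H-chromen-4-one
Product: 19 5-(benzyloxy)-7-hydroxy-2-(4-hydroxyphenyl)-6-methoxy-4H-chromen-4-one (5-O-benzylhispidulin)
Conditions: TFA (10 vol %), pentamethylbenzene (6 equiv), CH2Cl2, 0 °C, 1 h
Reagents that add atoms: none
Why: acidolysis of 4-methoxybenzyl aryl ethers with Friedel–Crafts capture of the stabilised cation by pentamethylbenzene, under which the plain benzyl ether on O5 should not ionise, so that only O7 and O4' are freed.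

Step 11
Reactants: 19 5-(benzyloxy)-7-hydroxy-2-(4-hydroxyphenyl)-6-methoxy-4H-chromen-4-one
Product: 21 disodium 5-O-benzylhispidulin 7,4'-disulfate, via bis(pyridinium) disulfate 20 (not isolated)
Conditions: SO3·pyridine (6 equiv), pyridine, rt to 40 °C, 12 h; aq. NaHCO3 to pH 8, 0 °C; evaporate; Sephadex LH-20 (MeOH–H2O)
Reagents that add atoms: sulfur trioxide–pyridine complex, O=S(=O)([O-])[n+]1ccccc1; sodium hydrogencarbonate, [Na+].OC([O-])=O
Why: O-sulfation of phenols with an amine–sulfur trioxide complex, in which only the 7- and 4'-hydroxyls are free because O5 is still benzylated, and exchange to the sodium salt removes pyridine, which would slow the hydrogenolysis that follows.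

Step 12
Reactants: 21 disodium 5-O-benzylhispidulin 7,4'-disulfate
Product: 23 hispidulin 7,4'-disulfate (free acid), via disodium hispidulin 7,4'-disulfate 22 (not isolated)
Conditions: H2 (1 atm), Pd/C (10 % palladium on carbon), MeOH–H2O, rt; filter; Dowex 50WX8 (H+ form), H2O, 4 °C; freeze-dry, store at −20 °C
Reagents that add atoms: none
Why: catalytic hydrogenolysis of a benzyl aryl ether, which aryl sulfate salts tolerate, frees the 5-OH that at once chelates to C4=O, and cold cation exchange replaces sodium by H+ before the aryl hydrogen sulfates can hydrolyse.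

## Compound list
1 | 2-methoxyresorcinol (2-methoxybenzene-1,3-diol) | COc1c(O)cccc1O | starting material
2 | [(2,4-dihydroxy-3-methoxyphenyl)methylidene]dimethylammonium chloride | COc1c(O)ccc(C=[N+](C)C)c1O.[Cl-] | intermediate
3 | 2,4-dihydroxy-3-methoxybenzaldehyde | COc1c(O)ccc(C=O)c1O | intermediate
4 | 2-hydroxy-3-methoxy-4-[(4-methoxybenzyl)oxy]benzaldehyde | COc1ccc(COc2ccc(C=O)c(O)c2OC)cc1 | intermediate
5 | 2-(benzyloxy)-3-methoxy-4-[(4-methoxybenzyl)oxy]benzaldehyde | COc1ccc(COc2ccc(C=O)c(OCc3ccccc3)c2OC)cc1 | intermediate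
6 | 2-(benzyloxy)-3-methoxy-4-[(4-methoxybenzyl)oxy]phenyl formate | COc1ccc(COc2ccc(OC=O)c(OCc3ccccc3)c2OC)cc1 | intermediate
7 | 2-(benzyloxy)-3-methoxy-4-[(4-methoxybenzyl)oxy]phenol | COc1ccc(COc2ccc(O)c(OCc3ccccc3)c2OC)cc1 | intermediate
8 | 2-(benzyloxy)-6-bromo-3-methoxy-4-[(4-methoxybenzyl)oxy]phenol | COc1ccc(COc2cc(Br)c(O)c(OCc3ccccc3)c2OC)cc1 | intermediate
9 | {2-(benzyloxy)-6-bromo-3-methoxy-4-[(4-methoxybenzyl)oxy]phenoxy}trimethylsilane | COc1ccc(COc2cc(Br)c(O[Si](C)(C)C)c(OCc3ccccc3)c2OC)cc1 | intermediate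
10 | lithium 2-(benzyloxy)-3-methoxy-4-[(4-methoxybenzyl)oxy]-6-(trimethylsilyl)phenoxide | COc1ccc(COc2cc([Si](C)(C)C)c([O-])c(OCc3ccccc3)c2OC)cc1.[Li+] | intermediate
11 | 2-(benzyloxy)-3-methoxy-4-[(4-methoxybenzyl)oxy]-6-(trimethylsilyl)phenyl trifluoromethanesulfonate | COc1ccc(COc2cc([Si](C)(C)C)c(OS(=O)(=O)C(F)(F)F)c(OCc3ccccc3)c2OC)cc1 | intermediate
12 | 4-iodophenol | Oc1ccc(I)cc1 | starting material
13 | 1-iodo-4-[(4-methoxybenzyl)oxy]benzene | COc1ccc(COc2ccc(I)cc2)cc1 | intermediate
14 | propiolic acid | C#CC(=O)O | starting material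
15 | 3-{4-[(4-methoxybenzyl)oxy]phenyl}prop-2-ynoic acid | COc1ccc(COc2ccc(C#CC(=O)O)cc2)cc1 | intermediate
16 | 3-(benzyloxy)-4-methoxy-5-[(4-methoxybenzyl)oxy]benzyne (1,2-didehydrobenzene) | COc1ccc(COC2=CC#CC(OCc3ccccc3)=C2OC)cc1 | intermediate
17 | 1-{2-(benzyloxy)-6-hydroxy-3-methoxy-4-[(4-methoxybenzyl)oxy]phenyl}-3-{4-[(4-methoxybenzyl)oxy]phenyl}prop-2-yn-1-one | COc1ccc(COc2ccc(C#CC(=O)c3c(O)cc(OCc4ccc(OC)cc4)c(OC)c3OCc5ccccc5)cc2)cc1 | intermediate
18 | 5-(benzyloxy)-6-methoxy-7-[(4-methoxybenzyl)oxy]-2-{4-[(4-methoxybenzyl)oxy]phenyl}-4H-chromen-4-one | COc1ccc(COc2ccc(-c3cc(=O)c4c(OCc5ccccc5)c(OC)c(OCc6ccc(OC)cc6)cc4o3)cc2)cc1 | intermediate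
19 | 5-(benzyloxy)-7-hydroxy-2-(4-hydroxyphenyl)-6-methoxy-4H-chromen-4-one (5-O-benzylhispidulin) | COc1c(O)cc2oc(-c3ccc(O)cc3)cc(=O)c2c1OCc4ccccc4 | intermediate
20 | bis(pyridinium) 5-O-benzylhispidulin 7,4'-disulfate | COc1c(OS(=O)(=O)[O-])cc2oc(-c3ccc(OS(=O)(=O)[O-])cc3)cc(=O)c2c1OCc4ccccc4.c5cc[nH+]cc5.c6cc[nH+]cc6 | intermediate
21 | disodium 5-O-benzylhispidulin 7,4'-disulfate | COc1c(OS(=O)(=O)[O-])cc2oc(-c3ccc(OS(=O)(=O)[O-])cc3)cc(=O)c2c1OCc4ccccc4.[Na+].[Na+] | intermediate
22 | disodium hispidulin 7,4'-disulfate | COc1c(OS(=O)(=O)[O-])cc2oc(-c3ccc(OS(=O)(=O)[O-])cc3)cc(=O)c2c1O.[Na+].[Na+] | intermediate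
23 | hispidulin 7,4'-disulfate (free acid, achiral) | COc1c(OS(=O)(=O)O)cc2oc(-c3ccc(OS(=O)(=O)O)cc3)cc(=O)c2c1O | target

Total step count: 12. Longest linear sequence: 10 (steps 1 to 6 and 9 to 12); steps 7 and 8 form the ring B branch.

Steps most likely to fail:

Step 9. The aryl anion may be protonated before it reaches the ester carbonyl (giving an aryl ester in place of the ketone), the phenoxide may close 5-exo to an aurone, or the propiolate may lose CO2 at 100 °C. The fallback sets out from 11 and 15 and comes back at 17. Aryne generation from 11 with CsF in DMF lets the formamide carbonyl insert with the same polarity (oxygen to C8a, carbon to C4a), and aqueous work-up should give 2-(benzyloxy)-6-hydroxy-3-methoxy-4-[(4-methoxybenzyl)oxy]benzaldehyde F1. Acid 15 is protodecarboxylated (CuCl cat., Et3N, MeCN, 60 °C) to 1-ethynyl-4-[(4-methoxybenzyl)oxy]benzene F2. Its lithium acetylide (n-BuLi, 2.2 equiv of acetylide, THF, −78 °C) adds to F1 to give the racemic propargylic alcohol 3-(benzyloxy)-2-(1-hydroxy-3-{4-[(4-methoxybenzyl)oxy]phenyl}prop-2-yn-1-yl)-4-methoxy-5-[(4-methoxybenzyl)oxy]phenol F3. MnO2 oxidation gives ynone 17, which is cyclised with Et2NH in EtOH to 18.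

Step 5. Bromine may enter at C5 beside the 4-methoxybenzyl ether, a second bromine may follow, or the para-alkoxyphenol may be oxidised to a quinone with loss of the 4-methoxybenzyl group. The fallback sets out from 7 and comes back at 11 by directed ortho-metalation. Phenol 7 and isopropyl isocyanate (Et3N cat.) give 2-(benzyloxy)-3-methoxy-4-[(4-methoxybenzyl)oxy]phenyl N-isopropylcarbamate F4. In situ N-silylation (TBSOTf, TMEDA), lithiation ortho to the carbamate (n-BuLi, TMEDA, −78 °C) and a TMSCl quench give, after work-up, 2-(benzyloxy)-3-methoxy-4-[(4-methoxybenzyl)oxy]-6-(trimethylsilyl)phenyl N-isopropylcarbamate F5. Et2NH and DBU in MeCN cleave the carbamate, and the phenoxide is triflated in the same flask with PhNTf2 to give 11.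

Step 12. The C2–C3 double bond may be reduced, the hindered benzyl ether may cleave slowly on the charged substrate, and sulfate may be lost during the acid exchange. The fallback sets out from 19 and comes back at 23, with the sulfates carried as neutral diesters. Diol 19 and 2,2,2-trichloroethyl chlorosulfate (Et3N, DMAP, THF) give 5-O-benzylhispidulin 7,4'-bis(2,2,2-trichloroethyl sulfate) F6. BCl3 (CH2Cl2, −78 °C) cleaves the peri benzyl ether with chelation to C4=O to give hispidulin 7,4'-bis(2,2,2-trichloroethyl sulfate) F7. Zn and HCO2NH4 in MeOH remove both trichloroethyl groups to give diammonium hispidulin 7,4'-disulfate F8, which is passed through the H+ resin as in step 12 to give 23.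

## Further compounds
F1 | step 9 | 2-(benzyloxy)-6-hydroxy-3-methoxy-4-[(4-methoxybenzyl)oxy]benzaldehyde | COc1ccc(COc2cc(O)c(C=O)c(OCc3ccccc3)c2OC)cc1
F2 | step 9 | 1-ethynyl-4-[(4-methoxybenzyl)oxy]benzene | COc1ccc(COc2ccc(C#C)cc2)cc1
F3 | step 9 | 3-(benzyloxy)-2-(1-hydroxy-3-{4-[(4-methoxybenzyl)oxy]phenyl}prop-2-yn-1-yl)-4-methoxy-5-[(4-methoxybenzyl)oxy]phenol (racemic) | COc1ccc(COc2ccc(C#CC(O)c3c(O)cc(OCc4ccc(OC)cc4)c(OC)c3OCc5ccccc5)cc2)cc1
F4 | step 5 | 2-(benzyloxy)-3-methoxy-4-[(4-methoxybenzyl)oxy]phenyl N-isopropylcarbamate | COc1ccc(COc2ccc(OC(=O)NC(C)C)c(OCc3ccccc3)c2OC)cc1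
F5 | step 5 | 2-(benzyloxy)-3-methoxy-4-[(4-methoxybenzyl)oxy]-6-(trimethylsilyl)phenyl N-isopropylcarbamate | COc1ccc(COc2cc([Si](C)(C)C)c(OC(=O)NC(C)C)c(OCc3ccccc3)c2OC)cc1
F6 | step 12 | 5-O-benzylhispidulin 7,4'-bis(2,2,2-trichloroethyl sulfate) | COc1c(OS(=O)(=O)OCC(Cl)(Cl)Cl)cc2oc(-c3ccc(OS(=O)(=O)OCC(Cl)(Cl)Cl)cc3)cc(=O)c2c1OCc4ccccc4
F7 | step 12 | hispidulin 7,4'-bis(2,2,2-trichloroethyl sulfate) | COc1c(OS(=O)(=O)OCC(Cl)(Cl)Cl)cc2oc(-c3ccc(OS(=O)(=O)OCC(Cl)(Cl)Cl)cc3)cc(=O)c2c1O
F8 | step 12 | diammonium hispidulin 7,4'-disulfate | COc1c(OS(=O)(=O)[O-])cc2oc(-c3ccc(OS(=O)(=O)[O-])cc3)cc(=O)c2c1O.[NH4+].[NH4+]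
A1 | direct plan | apigenin | O=c1cc(-c2ccc(O)cc2)oc2cc(O)cc(O)c12
A2 | direct plan | 5-hydroxy-2-(4-hydroxyphenyl)-4-oxo-6-(phenyliodonio)-4H-chromen-7-olate | O=c1cc(-c2ccc(O)cc2)oc2cc([O-])c([I+]c3ccccc3)c(O)c12
A3 | direct plan | hispidulin | COc1c(O)cc2oc(-c3ccc(O)cc3)cc(=O)c2c1O
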